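## Analysis of the target

The target (14) is a 6-aryl-5,7,4'-trihydroxyflavone: a chromen-4-one (rings A and C) with a 4-hydroxyphenyl ring B on C2 and, on C6, ring D, a benzene ring bonded through D1 that carries a methoxy group on D2 and a methyl ester on D5. It has no stereocentre; the only stereochemical element is the C6–D1 axis, flanked by O5–H, O7–H and the D2 methoxy group, and no descriptor is specified for it. The sensitive groups are the methyl ester (destroyed by hydroxide, only exchanged degenerately by methoxide in methanol), the single aryl methyl ether that must survive beside three free phenols, and the electron-rich ring A, which is easily halogenated or oxidised at C8. The methyl ether rules out a global demethylation as the last step. The main difficulty is the C6–D1 bond: it joins two carbons that both carry ortho oxygen, and on a finished 5,7-dioxygenated flavone C6 and C8 are hard to tell apart. The strategy rests on the oxygen pattern of ring A: C5, C7 and C8a carry oxygen and C4a carries the acyl carbon C4, the pattern of a folded tetraketide. C6 lies between two oxygenated carbons exactly as C3 does in a 4-hydroxy-2-pyranone, so ring D can be attached while C6 is still the nucleophilic C3 of a flat, unhindered pyranone, and ring A is folded around it afterwards.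

## Retrosynthetic reasoning

**14 to 13.** The last operation forms no skeletal bond: 14 is traced back to its 4'-O-benzyl ether 13. O4' is the only phenol that needs a mask, because a free phenol would consume base in the carbanion chemistry and turn the acyl donor into an unreactive phenoxide. A benzyl ether survives amide bases, alkoxide and the oxidative ring closure, and its hydrogenolysis leaves the pyranone double bond, the ester and the methyl ether alone.

**13 to 11.** Ring C is opened at O1–C2 and the C2=C3 bond is returned to the enone of chalcone 11. The forward reaction is an oxa-Michael closure to flavanone 12 followed by dehydrogenation in the same flask. The cut is placed here because a chalcone is what the polyketide folding delivers directly. The price is that 11 has two hydroxyls ortho to the acyl group, on C5 and on C8a, and only closure through O8a puts ring D on C6. O5–H is wedged between ring D and the carbonyl, so it should be the better hydrogen-bond donor to C4=O and the more shielded nucleophile, which favours closure through O8a. This is a preference and not a certainty, so the step sits where isomers can still be separated.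

**11 to 9 (key disconnection).** Ring A is cut at C4a–C5. The carbon chain unfolds to triketo ester 10, which is stored as pyranone 9, the lactone that ties C5 to the oxygen on C8a. This builds ring A without any aromatic substitution, releases all three ring A oxygens unprotected and brings ring D in already attached. The forward step must open the lactone, fold by Claisen and not by aldol closure, and leave the enone intact.

**9 to 4 and 7.** The C4–C4a bond is cut. The 6-methyl group of pyranone 4 is the only carbon acid after the hydroxyl, so its dianion 8 is the nucleophile. The acyl donor is the N-methoxy-N-methylamide 7, made from acid 5 through acyl imidazole 6. This amide stops at the ketone stage and keeps the acidic product masked until work-up. The forward reaction has to prefer the amide carbonyl over the ring D ester and over conjugate addition.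

**4 to 2 and 3.** The C6–D1 bond is cut while C6 is C3 of the pyranone. That carbon is a nucleophile, so its polarity is inverted through the phenyliodonium ylide 2, made from pyranone 1, and the partner is the purchasable boronic acid 3. Cutting here means the hindered biaryl bond is made on a small flat ring with no regiochemical question, since C3 is the only carbon of 1 between two oxygenated carbons.

## Alternatives that were turned down

**Alternative 1:** Ring D is disconnected across D3–D4 and D5–D6. In the forward direction the 2-aryl-3-methoxybutadiene A2 and methyl propiolate A3 combine in a thermal [4+2] cycloaddition to the cyclohexadiene A1, which is dehydrogenated to the arene later.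
- For: the donor methoxy group steers the ester into the 1,4-relationship that ring D needs. The phloroglucinol unit of A2 is symmetric, with two benzyloxy groups beside the axis and the allyloxy group opposite marking the future O1. After deallylation, acylation at either free position gives the same ketone, so ring D lands on C6 without ambiguity. On this point the alternative is stronger than the chosen route.
- Against: A2 carries a 2,6-disubstituted aryl group on an internal diene carbon, is crowded and must be made in several steps. The regiochemistry depends on methoxy outweighing aryl. The enol ether of A1 is labile to hydrolysis before aromatisation, and the allyl aryl ether is exposed to heat.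
- Comparison: after A1, rings C and B still have to be built in at least six further operations, and the sequence constructs the one ring that can be bought as 3. The chosen route offers seven steps in total and a key step of a known reaction type.

**Alternative 2:** The C6–D1 bond is disconnected on the intact flavone, with ring D held on O5 through a di-tert-butylsilylene bridge to the oxygen on D2. In the forward direction zerovalent palladium inserts into the D1–I bond of the bridged iodide A5 and the arylpalladium cleaves C6–H with carboxylate assistance, giving the bridged 6-arylflavone A4.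
- For: only C6–H is within reach of the tethered metal, so C6 against C8 is decided by geometry. This is stronger than the chosen route, and the coupling is a late step on a simple protected flavone.
- Against: A5 is an unsymmetrical diaryloxysilane that must be assembled on the chelated, poorly nucleophilic O5–H with a hindered silicon electrophile. Aryloxysilanes are labile to carbonate and carboxylate at the temperatures of C–H arylation. The seven-membered ring forms through an eight-membered palladacycle at an electron-rich C–H bond, for which there is no close analogy. Afterwards the bridge must be removed and the D2 hydroxyl methylated selectively in the presence of O5–H.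
- Comparison: the regiochemistry is better, but the central step is unprecedented and the tail is longer. The chosen route offers a known key reaction, purchasable inputs and no protecting groups on ring A.

**Alternative 3:** Ring A is disconnected into a vinylketene and an alkyne. In the forward direction, irradiation of the pyranonyl diazoketone A7 triggers a Wolff shift (C8a–C8). The ketene adds to the siloxyalkyne A8 (C5–C6 and C7–C8), and four-electron opening followed by six-electron closure (C4a–C5) gives the 5-hydroxy-7-silyloxyflavone A6.
- For: it is the most convergent plan. The polarity of the ynol ether fixes ring D on C6 next to the new C5 hydroxyl, and O5 and O7 emerge differentiated. On regiochemistry and convergence it is stronger than the chosen route.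
- Against: A8 is an aryl ynol silyl ether that has to be made through ynolate chemistry with organolithium bases while a methyl ester sits on the same ring. A7 needs a 6-aryl-4-oxopyran-2-carboxylic acid elaborated to the diazoketone. The 4-pyranone is itself a photoreactive chromophore. The C4a=C8a bond of a pyranone as the "vinyl" partner of this benzannulation has no analogy.
- Comparison: each partner would take about as many steps as the whole chosen sequence to precursor 9, and the key step is speculative. The chosen route offers short access from 1, 3 and 5 and a key step whose reaction type is established.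

Key step: step 5

Remark on the chemistry: the C6–D1 axis carries no descriptor in the target and is treated as freely rotating, so no atropselective step is planned. Flavone numbering (C4, C4a, C5 to C8a) is used for the ring A and C atoms in all intermediates, and D1, D2, D5 for ring D as defined above.

## Route

Step 1
Reactants: 1 4-hydroxy-6-methyl-2H-pyran-2-one
Product: 2 6-methyl-2-oxo-3-(phenyliodonio)-2H-pyran-4-olate
Conditions: PhI(OAc)2 (1.0 equiv), Na2CO3 (2 equiv), H2O, rt; the product is filtered off
Reagents that add atoms: (diacetoxyiodo)benzene, CC(=O)OI(OC(C)=O)c1ccccc1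
Why: Iodonium ylide formation of a cyclic β-dicarbonyl: the enolate of 1 attacks the trivalent iodine of PhI(OAc)2 at C3, the only carbon between two oxygenated carbons, and loss of both acetates gives the stable zwitterion 2.

Step 2
Reactants: 2 6-methyl-2-oxo-3-(phenyliodonio)-2H-pyran-4-olate; 3 2-methoxy-5-(methoxycarbonyl)phenylboronic acid
Product: 4 methyl 3-(4-hydroxy-6-methyl-2-oxo-2H-pyran-3-yl)-4-methoxybenzoate
Conditions: Pd(OAc)2 (5 mol %), P(t-Bu)3·HBF4 (10 mol %), K3PO4 (3 equiv), 3 (1.3 equiv), DME/H2O 4:1, rt; then 1 M HCl
Reagents that add atoms: none
Why: Suzuki–Miyaura-type coupling with the iodonium ylide as electrophile: zerovalent palladium inserts into the pyranonyl C–I bond and releases iodobenzene, the boronate transmetalates and reductive elimination forms the future C6–D1 bond. The bulky electron-rich phosphine allows room temperature, where the liberated iodobenzene reacts slowly, and K3PO4 in place of hydroxide spares the methyl ester.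

Step 3
Reactants: 5 (E)-3-[4-(benzyloxy)phenyl]prop-2-enoic acid
Product: 7 (E)-3-[4-(benzyloxy)phenyl]-N-methoxy-N-methylprop-2-enamide, via acyl imidazole 6 (not isolated)
Conditions: CDI (1.1 equiv), CH2Cl2, rt; then MeNHOMe·HCl (1.2 equiv), rt
Reagents that add atoms: N,O-dimethylhydroxylamine hydrochloride, CNOC.Cl; 1,1'-carbonyldiimidazole, O=C(n1ccnc1)n1ccnc1 (imidazole unit of 6 only)
Why: Amide formation through the acyl imidazole: CDI activates the acid without touching the E double bond or the benzyl ether, and the hydroxylamine displaces imidazole.

Step 4
Reactants: 4 methyl 3-(4-hydroxy-6-methyl-2-oxo-2H-pyran-3-yl)-4-methoxybenzoate; 7 (E)-3-[4-(benzyloxy)phenyl]-N-methoxy-N-methylprop-2-enamide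
Product: 9 methyl 3-{6-[(3E)-4-(4-benzyloxyphenyl)-2-oxobut-3-en-1-yl]-4-hydroxy-2-oxo-2H-pyran-3-yl}-4-methoxybenzoate, via dilithium dianion 8 (not isolated)
Conditions: LiN(i-Pr)2 (LDA, 2.2 equiv), THF/DMPU, −78 °C; then 7 (1.1 equiv), −78 to −40 °C; aq NH4Cl, then 1 M HCl to pH 3
Reagents that add atoms: lithium diisopropylamide, CC(C)[N-]C(C)C.[Li+] (lithium counter-ions of 8 only)
Why: Acylation of a β-dicarbonyl-type dianion with an N-methoxy-N-methylamide: the second equivalent of LDA deprotonates the 6-methyl group, and this most basic carbon of 8 adds to the amide carbonyl to form C4a–C4. The chelated tetrahedral adduct holds until work-up, so neither double addition nor quenching of 8 by the acidic product occurs, and at −78 °C the deactivated 4-methoxybenzoate ester should not compete.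

Step 5
Reactants: 9 methyl 3-{6-[(3E)-4-(4-benzyloxyphenyl)-2-oxobut-3-en-1-yl]-4-hydroxy-2-oxo-2H-pyran-3-yl}-4-methoxybenzoate
Product: 11 methyl 3-{3-[(2E)-3-(4-benzyloxyphenyl)prop-2-enoyl]-2,4,6-trihydroxyphenyl}-4-methoxybenzoate, via magnesium-chelated triketo ester 10 (not isolated)
Conditions: Mg(OMe)2 (about 8 equiv), MeOH, reflux; cold 1 M HCl, EtOAc; used directly
Reagents that add atoms: magnesium dimethoxide, C[O-].C[O-].[Mg+2] (methoxy group of 10 only, lost again on ring closure)
Why: Methoxide adds to the lactone carbonyl C5 and expels the enolate oxygen on C8a, giving triketo ester 10, which magnesium holds as a folded chelate through its 1,3-dicarbonyl units. The methylene C4a, acidified by the C4 and C8a carbonyls, attacks the ester carbonyl C5, methoxide leaves and the cyclohexanetrione tautomerises to the aromatic triol, which takes it out of all equilibria. The closest known reaction type is the Mg(OMe)2 refolding of 6-(2-oxoalkyl)-4-hydroxy-2-pyranones into acylphloroglucinols, applied here to a 3-aryl member with a cinnamoyl arm. Ring A closes in a 6-exo-trig mode at the ester carbonyl (enolendo with respect to the C4a=C8a enolate), which is a favoured mode, and no stereocentre forms. The step needs Claisen over aldol folding; the aldol closure of C6 onto C4 would make C6 quaternary, bearing ring D and the ester, so it cannot dehydrate to an arene and reverts. It also needs the enone to survive; conjugate addition of methanol is reversible and only the Claisen path ends in an aromatic sink. The ring D ester can only exchange methoxy for methoxy.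

Step 6
Reactants: 11 methyl 3-{3-[(2E)-3-(4-benzyloxyphenyl)prop-2-enoyl]-2,4,6-trihydroxyphenyl}-4-methoxybenzoate
Product: 13 methyl 3-{2-[4-(benzyloxy)phenyl]-5,7-dihydroxy-4-oxo-4H-chromen-6-yl}-4-methoxybenzoate, via racemic flavanone 12 (not isolated)
Conditions: I2 (10 mol %), DMSO, 120 °C; aq Na2S2O3; chromatography
Reagents that add atoms: none
Why: Iodine–DMSO oxidative cyclisation of a 2'-hydroxychalcone: 6-endo oxa-Michael closure gives flavanone 12 (C2 racemic and erased again), iodination at C3 and loss of HI give the flavone, and DMSO reoxidises HI. O5–H is buttressed by ring D into the hydrogen bond with C4=O and is screened by the twisted ring D, so closure should run mainly through O8a and place ring D on C6; any product of closure through O5 is removed by chromatography here.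

Step 7
Reactants: 13 methyl 3-{2-[4-(benzyloxy)phenyl]-5,7-dihydroxy-4-oxo-4H-chromen-6-yl}-4-methoxybenzoate
Product: 14 methyl 3-[5,7-dihydroxy-2-(4-hydroxyphenyl)-4-oxo-4H-chromen-6-yl]-4-methoxybenzoate
Conditions: H2 (1 atm), Pd/C (10 %), THF/MeOH, rt
Reagents that add atoms: none
Why: Hydrogenolysis of the benzyl aryl ether; the C2=C3 bond is part of the pyranone vinylogous ester and, like the methyl ester and the methyl ether, should be inert at 1 atm and room temperature.

## Compound list

1 | 4-hydroxy-6-methyl-2H-pyran-2-one | Cc1cc(O)cc(=O)o1 | starting material
2 | 6-methyl-2-oxo-3-(phenyliodonio)-2H-pyran-4-olate | Cc1cc([O-])c([I+]c2ccccc2)c(=O)o1 | intermediate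
3 | 2-methoxy-5-(methoxycarbonyl)phenylboronic acid | COC(=O)c1ccc(OC)c(B(O)O)c1 | starting material
4 | methyl 3-(4-hydroxy-6-methyl-2-oxo-2H-pyran-3-yl)-4-methoxybenzoate | COC(=O)c1ccc(OC)c(-c2c(O)cc(C)oc2=O)c1 | intermediate
5 | (E)-3-[4-(benzyloxy)phenyl]prop-2-enoic acid | O=C(O)/C=C/c1ccc(OCc2ccccc2)cc1 | starting material
6 | (E)-3-[4-(benzyloxy)phenyl]-1-(imidazol-1-yl)prop-2-en-1-one | O=C(/C=C/c1ccc(OCc2ccccc2)cc1)n1ccnc1 | intermediate (not isolated)
7 | (E)-3-[4-(benzyloxy)phenyl]-N-methoxy-N-methylprop-2-enamide | CON(C)C(=O)/C=C/c1ccc(OCc2ccccc2)cc1 | intermediate
8 | dilithium dianion of 4 (4-olate and 6-methylide) | [Li+].[Li+].COC(=O)c1ccc(OC)c(-c2c([O-])cc([CH2-])oc2=O)c1 | intermediate (not isolated)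
9 | methyl 3-{6-[(3E)-4-(4-benzyloxyphenyl)-2-oxobut-3-en-1-yl]-4-hydroxy-2-oxo-2H-pyran-3-yl}-4-methoxybenzoate | COC(=O)c1ccc(OC)c(-c2c(O)cc(CC(=O)/C=C/c3ccc(OCc4ccccc4)cc3)oc2=O)c1 | intermediate
10 | methyl 3-[(8E)-9-(4-benzyloxyphenyl)-1-methoxy-1,3,5,7-tetraoxonon-8-en-2-yl]-4-methoxybenzoate, present as its magnesium enolate chelate (C2 configurationally labile) | COC(=O)C(c1cc(C(=O)OC)ccc1OC)C(=O)CC(=O)CC(=O)/C=C/c1ccc(OCc2ccccc2)cc1 | intermediate (not isolated)
11 | methyl 3-{3-[(2E)-3-(4-benzyloxyphenyl)prop-2-enoyl]-2,4,6-trihydroxyphenyl}-4-methoxybenzoate | COC(=O)c1ccc(OC)c(-c2c(O)cc(O)c(C(=O)/C=C/c3ccc(OCc4ccccc4)cc3)c2O)c1 | intermediate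
12 | methyl 3-{2-[4-(benzyloxy)phenyl]-5,7-dihydroxy-4-oxo-3,4-dihydro-2H-chromen-6-yl}-4-methoxybenzoate (racemic) | COC(=O)c1ccc(OC)c(-c2c(O)cc3c(c2O)C(=O)CC(c2ccc(OCc4ccccc4)cc2)O3)c1 | intermediate (not isolated)
13 | methyl 3-{2-[4-(benzyloxy)phenyl]-5,7-dihydroxy-4-oxo-4H-chromen-6-yl}-4-methoxybenzoate | COC(=O)c1ccc(OC)c(-c2c(O)cc3oc(-c4ccc(OCc5ccccc5)cc4)cc(=O)c3c2O)c1 | intermediate
14 | methyl 3-[5,7-dihydroxy-2-(4-hydroxyphenyl)-4-oxo-4H-chromen-6-yl]-4-methoxybenzoate | COC(=O)c1ccc(OC)c(-c2c(O)cc3oc(-c4ccc(O)cc4)cc(=O)c3c2O)c1 | target

## Step count and risk

Total: 7 steps. Longest linear sequence: 6 steps (steps 1, 2, 4, 5, 6, 7); step 3 is a one-step side branch.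

**Step 5 (key step).**
- Risk: the ring-opened chain may be consumed through its enone before the Claisen closure, by conjugate addition of methoxide or of the C8 carbanion, or by retro-Claisen cleavage. The closure itself is slowed because the ester carbonyl C5 sits beside the arylated, easily enolised C6. The triol may also begin to close ring C during work-up.
- Fallback: the enone is taken out of the folding step. Setting out from 4, dianion 8 is acylated with N-methoxy-N-methylacetamide to give methyl 3-[4-hydroxy-2-oxo-6-(2-oxopropyl)-2H-pyran-3-yl]-4-methoxybenzoate F1. Mg(OMe)2 in methanol folds this simplest member of the substrate class into methyl 3-(3-acetyl-2,4,6-trihydroxyphenyl)-4-methoxybenzoate F2. A Claisen–Schmidt condensation of F2 with 4-benzyloxybenzaldehyde under NaOMe in methanol, chosen so that the ester can only exchange, then installs the styryl arm and returns to the route at 11.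

**Step 6.**
- Risk: ring closure through the hydroxyl beside ring D, which would carry ring D to C8, and electrophilic iodination of the free C8 position of the electron-rich ring.
- Fallback: closure and dehydrogenation are separated so that the wrong closure can be recycled. Setting out from 11, NaOAc in methanol at reflux closes ring C reversibly to flavanone 12 and its isomer methyl 3-{2-[4-(benzyloxy)phenyl]-5,7-dihydroxy-4-oxo-3,4-dihydro-2H-chromen-8-yl}-4-methoxybenzoate F3 (racemic). The two are separated, and F3 is returned to the same conditions, where it reopens to 11 and is redistributed. Pure 12 is dehydrogenated with DDQ in dioxane at reflux, neutral conditions that do not reopen ring C, and the route is rejoined at 13.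

**Step 4.**
- Risk: self-condensation, in which the dianion attacks the ring D ester of a second molecule, and conjugate addition to the β-carbon of the unsaturated amide instead of attack at its carbonyl.
- Fallback: an aldol addition followed by oxidation. Setting out from 4, dianion 8 is added at −78 °C to (E)-3-[4-(benzyloxy)phenyl]prop-2-enal, which reacts far faster than an ester and by 1,2-addition. This gives methyl 3-{6-[(3E)-4-(4-benzyloxyphenyl)-2-hydroxybut-3-en-1-yl]-4-hydroxy-2-oxo-2H-pyran-3-yl}-4-methoxybenzoate F4 (racemic). Oxidation of its allylic hydroxyl with MnO2 in CH2Cl2 returns to the route at 9.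

**Step 2.**
- Risk: transfer of phenyl in place of the pyranonyl group once iodobenzene accumulates, protodeiodination of the ylide, and protodeboronation of the ortho-methoxy boronic acid.
- Fallback: ligand coupling at lead in place of palladium catalysis. Setting out from 3, boron–lead exchange with Pb(OAc)4 and catalytic Hg(OAc)2 in CHCl3 gives [2-methoxy-5-(methoxycarbonyl)phenyl]lead triacetate F5. F5 arylates the β-dicarbonyl carbon C3 of 1 in CHCl3–pyridine, and the route is rejoined at 4.

## Further compounds

F1 | step 5 | methyl 3-[4-hydroxy-2-oxo-6-(2-oxopropyl)-2H-pyran-3-yl]-4-methoxybenzoate | COC(=O)c1ccc(OC)c(-c2c(O)cc(CC(C)=O)oc2=O)c1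
F2 | step 5 | methyl 3-(3-acetyl-2,4,6-trihydroxyphenyl)-4-methoxybenzoate | COC(=O)c1ccc(OC)c(-c2c(O)cc(O)c(C(C)=O)c2O)c1
F3 | step 6 | methyl 3-{2-[4-(benzyloxy)phenyl]-5,7-dihydroxy-4-oxo-3,4-dihydro-2H-chromen-8-yl}-4-methoxybenzoate (racemic) | COC(=O)c1ccc(OC)c(-c2c(O)cc(O)c3c2OC(c2ccc(OCc4ccccc4)cc2)CC3=O)c1
F4 | step 4 | methyl 3-{6-[(3E)-4-(4-benzyloxyphenyl)-2-hydroxybut-3-en-1-yl]-4-hydroxy-2-oxo-2H-pyran-3-yl}-4-methoxybenzoate (racemic) | COC(=O)c1ccc(OC)c(-c2c(O)cc(CC(O)/C=C/c3ccc(OCc4ccccc4)cc3)oc2=O)c1
F5 | step 2 | [2-methoxy-5-(methoxycarbonyl)phenyl]lead triacetate | COC(=O)c1ccc(OC)c([Pb](OC(C)=O)(OC(C)=O)OC(C)=O)c1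
A1 | alternative 1 | methyl 5-[4-(allyloxy)-2,6-bis(benzyloxy)phenyl]-4-methoxycyclohexa-1,4-diene-1-carboxylate | COC(=O)C1=CCC(OC)=C(c2c(OCc3ccccc3)cc(OCC=C)cc2OCc2ccccc2)C1
A2 | alternative 1 | 5-(allyloxy)-1,3-bis(benzyloxy)-2-(3-methoxybuta-1,3-dien-2-yl)benzene | C=C(OC)C(=C)c1c(OCc2ccccc2)cc(OCC=C)cc1OCc1ccccc1
A3 | alternative 1 | methyl propiolate | C#CC(=O)OC
A4 | alternative 2 | di-tert-butylsilylene-bridged 7-benzyloxy-2-(4-benzyloxyphenyl)-6-arylflavone (O5 and the D2 oxygen joined through silicon) | COC(=O)c1ccc2c(c1)-c1c(OCc3ccccc3)cc3oc(-c4ccc(OCc5ccccc5)cc4)cc(=O)c3c1O[Si](C(C)(C)C)(C(C)(C)C)O2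
A5 | alternative 2 | methyl 4-{[7-(benzyloxy)-2-(4-benzyloxyphenyl)-4-oxo-4H-chromen-5-yl]oxy(di-tert-butyl)silyloxy}-3-iodobenzoate | COC(=O)c1ccc(O[Si](C(C)(C)C)(C(C)(C)C)Oc2cc(OCc3ccccc3)cc3oc(-c4ccc(OCc5ccccc5)cc4)cc(=O)c23)c(I)c1
A6 | alternative 3 | methyl 3-{2-[4-(benzyloxy)phenyl]-5-hydroxy-4-oxo-7-[tri(propan-2-yl)silyloxy]-4H-chromen-6-yl}-4-methoxybenzoate | COC(=O)c1ccc(OC)c(-c2c(O[Si](C(C)C)(C(C)C)C(C)C)cc3oc(-c4ccc(OCc5ccccc5)cc4)cc(=O)c3c2O)c1
A7 | alternative 3 | 2-[4-(benzyloxy)phenyl]-6-(diazoacetyl)-4H-pyran-4-one | [N-]=[N+]=CC(=O)c1cc(=O)cc(-c2ccc(OCc3ccccc3)cc2)o1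
A8 | alternative 3 | methyl 4-methoxy-3-{[tri(propan-2-yl)silyloxy]ethynyl}benzoate | COC(=O)c1ccc(OC)c(C#CO[Si](C(C)C)(C(C)C)C(C)C)c1
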